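The numbers in the tables are calculated from invented constants.

In the birch flask D stands flat at 0.0168 M, so 0.0333 M of the L charged is a leftover that did not become D. Before repeating the run, we must decide what to change to recover some of it.

| flask | L | J | Z | remark | time | volume of the second phase over the first |
|---|---|---|---|---|---|---|
| birch | 0.050 M | 0.090 M | 0.050 M | the very flask that is asked about, followed so far |  |  |
| ash | 0.10 M | 0.090 M | 0.050 M | run made earlier |  |  |
| flask | 0.050 M | 0.0900 M | 0.0500 M |  | 80 min | 0.50 |

| run | time / min | D / % |
|---|---|---|
| birch | 2.00 | 9.3 |
| birch | 3.00 | 15.2 |
| birch | 4.00 | 20.4 |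
| birch | 6.00 | 27.0 |
| birch | 10.0 | 32.6 |
| birch | 15.0 | 33.5 |
| birch | 25.0 | 33.5 |
| ash | 12.0 | 41.1 |
| ash | 25.0 | 49.7 |
| ash | 30.0 | 50.6 |
| ash | 50.0 | 49.6 |
| ash | 60.0 | 50.8 |
| ash | 80.0 | 49.8 |

(readings scatter by 0.3 percentage points)

- how much D there is at 80 min, in percent of the L charged
- the change that raises the amount of D at 80 min, in percent of the L charged most ("none" if none brings more than 2 percentage points) (eta / gamma / none)
- amount of D at 80 min, in percent of the L charged, after gamma

- eta: doubling the transfer coefficient of J, all else as stated
- gamma: doubling the amount of J, all else as stated

- in the second phase: J; everything else is in the first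
- charges count per volume of the first phase; a concentration in a rate is the amount of a species over the volume of its own phase; every rate counts per litre of the first phase
- the earlier runs hold the two phases in the same ratio of volumes as the flask asked about

Our own reckoning takes that leftover as L lost one for one to Z, and it assumes that the reagent making D holds steady. We divide the rate of D by the rate of that loss, so that L and time drop out. D gained per Z lost then goes as one over Z, and summing over the run gives D as a constant times ln(starting Z / final Z). That constant is the crossover level, the amount of Z at which L goes equally to D and to the loss, a selectivity factor written as a concentration. On that reckoning birch ends with Z at 0.0168 M, so its readings give a crossover level of 0.0153 M.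

The ash run tests this on a different charge. Making its 0.0498 M of D at that level leaves Z at 0.00194 M, so D and the loss together account for 0.0979 M of its 0.10 M of L. Birch reads the same at 15.0 min and 25.0 min, and ash stays flat from 30.0 min to 80.0 min, so we expect the birch plateau at 80 min, leave the time alone and try to raise the crossover level instead.

The forecast gives 33.5 % and chooses gamma, doubling J, with 47 % after it, holding that “Doubling J doubles the supply whatever the regime”. Our formula turns that 47 % into a crossover level of 0.0311 M, twice ours.

The flask gives 33.4 % at 80 min, with 0 % of its L and 34 % of its Z left, and it stood at 33.4 % already at 20.0 min. The best change is gamma, doubling J, at 9.7 percentage points against 6.1 points for doubling the transfer coefficient. It brings D to 43.1 %, which our formula reads as a crossover level of 0.0256 M, lower than the forecast's 0.0311 M.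

    L + Q → D (k = 0.221 L mol⁻¹ s⁻¹)
    Q ⇌ J, rate k2*([Q] - [J]/K2) per volume of the first phase (partition coefficient = 2.90, kL = 0.00241 s⁻¹)
    L + Z → E (k = 0.142 L mol⁻¹ s⁻¹)
    L → X (k = 1.78 × 10⁻⁵ s⁻¹)

Take the same flask with 0.20 M of Z. Counting the full L charge as lost to Z puts Z at 0.150 M in this reckoning, and our crossover level then gives 8.81 % of the L charged as D. The computed neighbour gives 3.96 %, less than that, with 76 % of its Z left.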